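**Assumption:** 2'-hydroxy-4'-methylacetophenone (made from m-cresol) is bought commercially. The enantiomer of the Rh catalyst is chosen to give the (5R)-cycloheptatriene (compound 8).

Guaiane numbering is used in names: C1/C5 are the ring fusion, C4 carries the C15 methyl, C7 carries C11, and C10 carries the methyl. "Face A" is the face that carries 10-Me, 8-O and 7-C11 in the target.

## Retrosynthetic overview
1. Torilin comes from the C8/C11 diol by selective angelation and then acetylation. The diol comes from the ketal-protected enone after thermodynamic C1 epimerisation.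
2. The 2-methylcyclopent-2-enone comes from a hydroazulen-4-one by C3 oxygenation to a diosphenol, conversion to the vinyl triflate, and methylation at C4.
3. The all-cis C7/C8/C10 pattern comes from face-selective syn-hydrogenation of a cycloheptatriene, controlled by the single C5 stereocentre.
4. An enantioselective intramolecular Buchner reaction of an aryl-propyl diazoketone forms the seven-membered ring (by dearomatisation) and the cyclopentanone in one step.
5. The diazoketone comes from an arylpropanoic acid built on a cyclic-ketal-protected arene, which is made from 2'-hydroxy-4'-methylacetophenone.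

## Route

**Step 1**
Reactants: 1, 2'-hydroxy-4'-methylacetophenone
Product: 2, 2-(2-hydroxy-4-methylphenyl)propan-2-ol
Conditions: MeMgBr (3.5 equiv), THF, 0 → 60 °C; aq. NH4Cl workup
Reagents that add atoms: methylmagnesium bromide, C[Mg]Br
Why: Grignard addition to the aryl ketone (after phenoxide formation) creates the C11 carbinol carbon with its C12/C13 methyls.

**Step 2**
Reactants: 2
Product: 3, 2,2,4,4,7-pentamethyl-4H-1,3-benzodioxine
Conditions: Me2C(OMe)2 (5 equiv), PPTS (5 mol %), CH2Cl2, 25 °C
Reagents that add atoms: 2,2-dimethoxypropane, COC(C)(C)OC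
Why: Transketalisation gives the six-membered acetonide of the o-hydroxycumyl diol, which protects both the future C8 and C11 oxygens and ties them together for the later syn-hydrogenation.

**Step 3**
Reactants: 3
Product: 4, 6-bromo-2,2,4,4,7-pentamethyl-4H-1,3-benzodioxine
Conditions: NBS (1.05 equiv), MeCN, solid NaHCO3, 0 °C, dark
Reagents that add atoms: N-bromosuccinimide, O=C1CCC(=O)N1Br
Why: Electrophilic aromatic bromination goes at the one unhindered position para to the ketal oxygen, which becomes the future ring-fusion carbon C1.

**Step 4**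
Reactants: 4; 5, β-propiolactone
Product: 6, 3-(2,2,4,4,7-pentamethyl-4H-1,3-benzodioxin-6-yl)propanoic acid
Conditions: Mg, THF, reflux (ArMgBr); then CuI (10 mol %), 5, THF, −20 → 0 °C; pH 4 phosphate workup
Reagents that add atoms: β-propiolactone, O=C1CCO1
Why: The Cu-catalysed aryl Grignard opens the lactone by SN2 at the O–CH2 carbon, installing CH2CH2CO2H (C2, C3, C4 of the future cyclopentanone).

**Step 5**
Reactants: 6
Product: 7, 1-diazo-4-(2,2,4,4,7-pentamethyl-4H-1,3-benzodioxin-6-yl)butan-2-one
Conditions: i-BuOCOCl, NMM, THF, −15 °C; then CH2N2, Et2O, 0 °C → rt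
Reagents that add atoms: diazomethane, C=[N+]=[N-]
Why: The mixed anhydride plus CH2N2 (Arndt–Eistert-type acylation) gives the α-diazoketone under acid-free conditions that the ketal tolerates.

**Step 6 (key step)**
Reactants: 7
Product: 8, (5R)-8,11-(isopropylidenedioxy)-15-norguaia-1(10),6,8-trien-4-one (cycloheptatriene fused to a cyclopentanone and to the cyclic ketal)
Conditions: Rh2(PTTL)4 (1 mol %, enantiomer giving 5R), CH2Cl2 (0.01 M), 0 → 25 °C, slow addition of 7
Reagents that add atoms: none (N2 is lost)
Why: Proposed new method: the Rh-carbenoid adds to the ipso/ortho bond of the arene, which breaks aromaticity and gives a norcaradiene that opens to the cycloheptatriene; the carbene carbon C5 is the only stereocentre formed, and the chiral dirhodium carboxylate sets its configuration by facial selection on the arene. This is an enantioselective intramolecular Buchner (azulenone-forming) reaction applied to a fully substituted arene, and attack occurs at the only unsubstituted ortho CH.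

**Step 7**
Reactants: 8
Product: 9, all-cis 8,11-(isopropylidenedioxy)-15-norguaian-4-one (H1, H5, H7, H8, H10 all on the face opposite face A)
Conditions: H2 (50 bar), 5% Rh/Al2O3, EtOAc, 25 °C
Reagents that add atoms: none (H2 adds only hydrogen)
Why: Proposed new method: the C4 arm at C5 blocks face A, so all three C=C bonds take H2 syn from the other face and set H7, H8 and H10 there, placing Me10, C11 and O8 on face A. The cis-fused dioxane forces the C7/C8 pair to be cis. The closest known chemistry is Rh-catalysed cis-hydrogenation of polyenes and arenes.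

**Step 8**
Reactants: 9
Product: 10, 3-hydroxy-4-ketone (C3 epimer mixture)
Conditions: LDA (1.1 equiv), THF, −78 °C; then Davis oxaziridine (1.3 equiv), −78 °C
Reagents that add atoms: 2-(phenylsulfonyl)-3-phenyloxaziridine, O=S(=O)(c1ccccc1)N1OC1c1ccccc1
Why: Kinetic deprotonation occurs at the unhindered C3 methylene rather than the ring-fusion methine C5, and oxaziridine O-transfer gives the α-ketol; the new C3 centre is destroyed in the next step.

**Step 9**
Reactants: 10
Product: 11, diosphenol (3-oxo-4-hydroxy-Δ4, C1-H on the hydrogenation face)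
Conditions: Dess–Martin periodinane (2 equiv), NaHCO3, CH2Cl2, 25 °C
Reagents that add atoms: none
Why: Oxidation of the α-ketol gives the 3,4-dione, which enolises toward the substituted C5 as a cyclotene-type diosphenol; this removes the C5 stereocentre, whose only job was to direct step 7.

**Step 10**
Reactants: 11
Product: 12, C4 vinyl triflate
Conditions: Tf2O (1.3 equiv), pyridine (3 equiv), CH2Cl2, −78 → 0 °C
Reagents that add atoms: trifluoromethanesulfonic anhydride, O=S(=O)(C(F)(F)F)OS(=O)(=O)C(F)(F)F
Why: O-Triflation of the enol OH (enol triflation) makes C4 a cross-coupling handle.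

**Step 11**
Reactants: 12
Product: 13, 1-epi enone (3-oxo-Δ4 with the 4-methyl in place; C1-H cis to H10)
Conditions: Me2Zn (3 equiv), Pd(PPh3)4 (10 mol %), THF, 60 °C
Reagents that add atoms: dimethylzinc, C[Zn]C
Why: Negishi methylation of the α-triflyloxy enone installs C15 without touching the ketone or the ketal.

**Step 12**
Reactants: 13
Product: 14, enone acetonide with C1-H trans to H10 (C2 trans to Me10)
Conditions: DBU (3 equiv), toluene, 110 °C, 12 h
Reagents that add atoms: none
Why: γ-Deprotonation through the extended dienolate equilibrates C1 to the more stable isomer, in which the C1–C2 bond is trans to the C10 methyl as in torilin; C7, C8 and C10 cannot enolise.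

**Step 13**
Reactants: 14
Product: 15, (1,7,8,10-configured) 8,11-dihydroxy-3-oxoguai-4-ene
Conditions: PPTS (20 mol %), MeOH/H2O (9:1), 50 °C
Reagents that add atoms: none (water supplies only H; the ketal carbon leaves as acetone)
Why: Mild acid hydrolysis of the acetonide releases the cis-related C8 secondary and C11 tertiary alcohols without disturbing the enone.

**Step 14**
Reactants: 15; 16, angelic acid
Product: 17, 8-O-angeloyl-11-hydroxy-3-oxoguai-4-ene
Conditions: 16 + 2,4,6-Cl3C6H2COCl, Et3N, THF, 25 °C (mixed anhydride); then 15, DMAP (3 equiv), toluene, 25 °C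
Reagents that add atoms: angelic acid, C/C=C(/C)C(=O)O
Why: Yamaguchi esterification acylates only the secondary C8 alcohol, leaves the tertiary C11 alcohol free, and keeps the (Z)-angelate geometry under mild conditions.

**Step 15**
Reactants: 17
Product: 18, torilin
Conditions: Ac2O (10 equiv), DMAP (3 equiv), Et3N (10 equiv), CH2Cl2, 40 °C
Reagents that add atoms: acetic anhydride, CC(=O)OC(C)=O
Why: DMAP-catalysed acylation acetylates the remaining tertiary alcohol (C11) without affecting the angelate or the enone.

## Compound list
1 | 2'-hydroxy-4'-methylacetophenone | CC(=O)c1ccc(C)cc1O | starting material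
2 | 2-(2-hydroxy-4-methylphenyl)propan-2-ol | CC(C)(O)c1ccc(C)cc1O | intermediate
3 | 2,2,4,4,7-pentamethyl-4H-1,3-benzodioxine | CC1(C)Oc2cc(C)ccc2C(C)(C)O1 | intermediate
4 | 6-bromo-2,2,4,4,7-pentamethyl-4H-1,3-benzodioxine | CC1(C)Oc2cc(C)c(Br)cc2C(C)(C)O1 | intermediate
5 | β-propiolactone | O=C1CCO1 | starting material
6 | 3-(2,2,4,4,7-pentamethyl-4H-1,3-benzodioxin-6-yl)propanoic acid | CC1(C)Oc2cc(C)c(CCC(=O)O)cc2C(C)(C)O1 | intermediate
7 | 1-diazo-4-(2,2,4,4,7-pentamethyl-4H-1,3-benzodioxin-6-yl)butan-2-one | CC1(C)Oc2cc(C)c(CCC(=O)C=[N+]=[N-])cc2C(C)(C)O1 | intermediate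
8 | (5R)-Buchner cycloheptatrienone | O=C1CCC2=C(C)C=C3OC(C)(C)OC(C)(C)C3=C[C@@H]12 | intermediate
9 | all-cis saturated ketone acetonide | CC1(C)O[C@@H]2C[C@H](C)[C@@H]3CCC(=O)[C@@H]3C[C@@H]2C(C)(C)O1 | intermediate
10 | 3-hydroxy-4-ketone (C3 unspecified) | CC1(C)O[C@@H]2C[C@H](C)[C@@H]3CC(O)C(=O)[C@@H]3C[C@@H]2C(C)(C)O1 | intermediate
11 | diosphenol | CC1(C)O[C@@H]2C[C@H](C)[C@@H]3CC(=O)C(O)=C3C[C@@H]2C(C)(C)O1 | intermediate
12 | vinyl triflate | CC1(C)O[C@@H]2C[C@H](C)[C@@H]3CC(=O)C(OS(=O)(=O)C(F)(F)F)=C3C[C@@H]2C(C)(C)O1 | intermediate
13 | 1-epi enone acetonide | CC1(C)O[C@@H]2C[C@H](C)[C@@H]3CC(=O)C(C)=C3C[C@@H]2C(C)(C)O1 | intermediate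
14 | enone acetonide, C1 equilibrated | CC1(C)O[C@@H]2C[C@H](C)[C@H]3CC(=O)C(C)=C3C[C@@H]2C(C)(C)O1 | intermediate
15 | 8,11-dihydroxy-3-oxoguai-4-ene (diol) | O[C@@H]1C[C@H](C)[C@H]2CC(=O)C(C)=C2C[C@@H]1C(C)(C)O | intermediate
16 | angelic acid | C/C=C(/C)C(=O)O | starting material
17 | 8-O-angelate, 11-OH | C/C=C(/C)C(=O)O[C@@H]1C[C@H](C)[C@H]2CC(=O)C(C)=C2C[C@@H]1C(C)(C)O | intermediate
18 | torilin | C/C=C(/C)C(=O)O[C@@H]1C[C@H](C)[C@H]2CC(=O)C(C)=C2C[C@@H]1C(C)(C)OC(C)=O | target

**Total steps:** 15
**Longest linear sequence:** 15 steps (compound 1 to 18; the angelic acid branch is one step)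

## Three steps most likely to fail
1. **Step 6 (enantioselective Buchner on the tetrasubstituted arene).** The ee, regiochemistry or yield may be poor because the attacked ortho carbon sits next to the bulky ketal carbon.
   Fallback: run the reaction racemic with Rh2(OAc)4 and carry racemic material to diol 15. Resolve by lipase-catalysed acylation of the C8 alcohol with vinyl acetate, then complete the angelate and acetate steps on the desired enantiomer.
2. **Step 7 (all-syn hydrogenation).** Diastereoselectivity may be poor, or the ketone or cyclopropane-like intermediates may be over-reduced.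
   Fallback: hydrolyse the ketal of the Buchner product to the C8-ketone dienone. Set C7 and C10 by hydroxyl-directed Crabtree hydrogenation using the free C11 alcohol, then reduce the C8 ketone with a hindered hydride and correct C8 by Mitsunobu inversion if needed.
3. **Step 11 (Pd methylation of the hindered tetrasubstituted α-triflyloxy enone).** Oxidative addition or transmetalation may be too slow.
   Fallback: replace steps 8–11 with MeLi/CeCl3 addition to ketone 9, Burgess dehydration to the Δ4(5) alkene, and Pd(OH)2/C–TBHP allylic oxidation at C3.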